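The phthalide is cut at both bonds of its CH2 group (B5–CH2 and CH2–O). On ring B, the phthalide arene, the lactone carbonyl carbon is attached to B4, whose neighbours are oxygen-bearing B3 and the CH2-bearing B5; a free B4 carboxylic acid therefore has a single ortho C–H bond. Palladium-catalysed, carboxylate-directed C–H functionalisation with CH2Br2 should add the one-carbon unit at B5 and close the five-membered lactone in one operation. Its precursor is the complete depsidone carrying B4–CO2H beside B5–H, with benzyl ethers on the ring A phenol, on B3 and on the B2 hydroxymethyl group, and a benzyl ester on ring A.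

Key step: step 17

Locants: ring B = B1 (C–O of the depsidone ester), B2 (C–CH2OH), B3 (C–OH), B4 (C bearing the lactone C=O), B5 (C bearing the lactone CH2), B6 (C–O of the diaryl ether). Ring A is described in words: going round from the methyl-bearing carbon it carries a C–H, the phenol carbon, the carboxyl carbon, the diaryl ether carbon and the carbon bearing the depsidone carbonyl (the ring A acyl carbon).

Assumption: 2,6-difluoro-4-methylbenzoic acid and 2,4-dihydroxybenzoic acid are taken as catalogue chemicals.

Design notes:
- Permanent protection is benzyl throughout (ring A phenol as benzyl ether, ring A carboxyl as benzyl ester, B3–OBn, B2–CH2OBn), so that one neutral hydrogenolysis finishes the synthesis. A methyl ester on ring A or an acetate at B2 could only be removed with base, which would open the seven-membered aryl ester. Aryl methyl ethers would need a Lewis acid at temperatures at which the B2 benzylic position could ionise.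
- The ring A carboxyl must stay esterified in the key step: as a free, doubly ortho-oxygenated acid it would be prone to palladium-mediated protodecarboxylation.
- The diaryl ether is made with ring A as the electrophile (fluoride flanked by two carbonyl groups) and ring B as the phenol. A ring A hydroxyl between two carbonyl groups would be a poor nucleophile for copper-mediated arylation.
- Ring B needs a free hydroxyl at B6 and separately removable groups at B1 and B3, which a 2,4-dihydroxybenzoate provides and a uniformly etherified trioxygenated benzoate would not.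
- Three orthogonal sets are used: allyl ether at B1 (zerovalent palladium), tert-butyl ester at B4 (acid), benzyl for everything else (hydrogenolysis).

**Fragment 1 (ring A)**

Step 1
Reactants: 1 2,6-difluoro-4-methylbenzoic acid
Product: 2 benzyl 2,6-difluoro-4-methylbenzoate
Conditions: BnBr, K2CO3, DMF, rt
Reagents that add atoms: benzyl bromide, BrCc1ccccc1
Why: Carboxylate O-alkylation (SN2 esterification) with a benzylic halide is not hindered by the ortho fluorines, and the benzyl ester makes any alkoxide exchange in the next step degenerate.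

Step 2
Reactants: 2 benzyl 2,6-difluoro-4-methylbenzoate
Product: 3 benzyl 2-(benzyloxy)-6-fluoro-4-methylbenzoate
Conditions: BnOH (1.05 equiv), NaH, THF, 0 °C → rt
Reagents that add atoms: benzyl alcohol, OCc1ccccc1
Why: Nucleophilic aromatic substitution (SNAr) of one of two equivalent fluorides ortho to the ester by sodium benzyloxide should stop after a single substitution because the new alkoxy group deactivates the ring.

Step 3
Reactants: 3 benzyl 2-(benzyloxy)-6-fluoro-4-methylbenzoate
Product: 4 benzyl 6-(benzyloxy)-3-bromo-2-fluoro-4-methylbenzoate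
Conditions: NBS, MeCN, rt, dark
Reagents that add atoms: N-bromosuccinimide, O=C1CCC(=O)N1Br
Why: Electrophilic aromatic bromination should take the position para to the benzyloxy group, between F and CH3, the normal site for alkoxyarenes with this reagent, while the ortho position is crowded between OBn and CH3.

Step 4
Reactants: 4 benzyl 6-(benzyloxy)-3-bromo-2-fluoro-4-methylbenzoate
Product: 6 benzyl 6-(benzyloxy)-2-fluoro-3-formyl-4-methylbenzoate, via ring A arylmagnesium chloride 5 (not isolated)
Conditions: i-PrMgCl·LiCl, THF, −15 → 0 °C; DMF; aq. NH4Cl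
Reagents that add atoms: N,N-dimethylformamide, CN(C)C=O
Why: Bromine–magnesium exchange, accelerated by the ortho fluorine, gives an arylmagnesium species that tolerates the doubly flanked benzyl ester at low temperature and is formylated by DMF (Bouveault-type formylation).

**Fragment 2 (ring B)**

Step 5
Reactants: 7 2,4-dihydroxybenzoic acid
Product: 8 tert-butyl 2,4-dihydroxybenzoate
Conditions: Me2NCH(O-t-Bu)2, toluene, 80 °C
Reagents that add atoms: N,N-dimethylformamide di-tert-butyl acetal, CN(C)C(OC(C)(C)C)OC(C)(C)C
Why: Esterification with an amide acetal transfers the tert-butyl group only to the carboxylic acid, which activates the reagent by protonation, whereas the phenols are not alkylated.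

Step 6
Reactants: 8 tert-butyl 2,4-dihydroxybenzoate
Product: 9 tert-butyl 4-(allyloxy)-2-hydroxybenzoate
Conditions: allyl bromide (1.05 equiv), K2CO3, acetone, reflux
Reagents that add atoms: allyl bromide, C=CCBr
Why: Williamson etherification is selective for the 4-hydroxyl because the 2-hydroxyl is tied up in a hydrogen bond to the ester carbonyl.

Step 7
Reactants: 9 tert-butyl 4-(allyloxy)-2-hydroxybenzoate
Product: 10 tert-butyl 4-(allyloxy)-3-formyl-2-hydroxybenzoate
Conditions: MgCl2, Et3N, (CH2O)n, MeCN, reflux
Reagents that add atoms: paraformaldehyde (formaldehyde), C=O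
Why: The magnesium-mediated ortho-formylation of phenols (Casnati–Skattebøl reaction) delivers formaldehyde inside a magnesium phenoxide complex to the only free ortho position, position 3 between the two oxygens, and excess formaldehyde oxidises the hydroxymethyl stage to the aldehyde.

Step 8
Reactants: 10 tert-butyl 4-(allyloxy)-3-formyl-2-hydroxybenzoate
Product: 11 tert-butyl 4-(allyloxy)-2-hydroxy-3-(hydroxymethyl)benzoate
Conditions: NaBH4, THF/MeOH, 0 °C
Reagents that add atoms: none
Why: Borohydride reduction of an aryl aldehyde is chemoselective beside the tert-butyl ester and the allyl ether.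

Step 9
Reactants: 11 tert-butyl 4-(allyloxy)-2-hydroxy-3-(hydroxymethyl)benzoate
Product: 12 tert-butyl 4-(allyloxy)-2-(benzyloxy)-3-[(benzyloxy)methyl]benzoate
Conditions: NaH (2.4 equiv), BnBr (2.4 equiv), DMF, 0 °C → rt
Reagents that add atoms: benzyl bromide, BrCc1ccccc1
Why: Double Williamson etherification of the phenoxide and the primary alkoxide should be clean because the tert-butyl ester resists alkoxide attack.

Step 10
Reactants: 12 tert-butyl 4-(allyloxy)-2-(benzyloxy)-3-[(benzyloxy)methyl]benzoate
Product: 13 tert-butyl 4-(allyloxy)-2-(benzyloxy)-3-[(benzyloxy)methyl]-5-iodobenzoate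
Conditions: NIS, TFA (cat.), MeCN, rt
Reagents that add atoms: N-iodosuccinimide, O=C1CCC(=O)N1I
Why: Electrophilic aromatic iodination should take position 5, the only activated free position (ortho to the allyloxy and para to the benzyloxy group), since position 6 lies ortho to the ester and meta to both ethers.

Step 11
Reactants: 13 tert-butyl 4-(allyloxy)-2-(benzyloxy)-3-[(benzyloxy)methyl]-5-iodobenzoate
Product: 16 tert-butyl 4-(allyloxy)-2-(benzyloxy)-3-[(benzyloxy)methyl]-5-hydroxybenzoate, via ring B arylmagnesium chloride 14 (not isolated), via dimethyl arylboronate 15 (not isolated)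
Conditions: i-PrMgCl·LiCl, THF, −20 °C; B(OMe)3, −20 °C → rt; then 30% H2O2, AcOH, 0 °C
Reagents that add atoms: hydrogen peroxide, OO
Why: Iodine–magnesium exchange at low temperature tolerates the tert-butyl ester, and borylation followed by peroxide oxidation of the arylboronate (aryl shift from boron to oxygen) gives the phenol without a palladium catalyst, which could engage the ortho allyl ether in a Heck cyclisation.

**Union and endgame**

Step 12
Reactants: 6 benzyl 6-(benzyloxy)-2-fluoro-3-formyl-4-methylbenzoate; 16 tert-butyl 4-(allyloxy)-2-(benzyloxy)-3-[(benzyloxy)methyl]-5-hydroxybenzoate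
Product: 17 diaryl ether aldehyde: benzyl 2-[2-(allyloxy)-4-(benzyloxy)-3-[(benzyloxy)methyl]-5-(tert-butoxycarbonyl)phenoxy]-6-(benzyloxy)-3-formyl-4-methylbenzoate
Conditions: K2CO3, DMF, 60 °C
Reagents that add atoms: none
Why: In this SNAr reaction the fluoride is activated by an ortho formyl and an ortho ester group and the electron-rich phenoxide carries only one ortho substituent, so the diaryl ether between ring A and B6 should form without a metal catalyst.

Step 13
Reactants: 17 diaryl ether aldehyde
Product: 18 diaryl ether acid: 2-[2-(allyloxy)-4-(benzyloxy)-3-[(benzyloxy)methyl]-5-(tert-butoxycarbonyl)phenoxy]-4-(benzyloxy)-3-[(benzyloxy)carbonyl]-6-methylbenzoic acid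
Conditions: NaClO2, NaH2PO4, 2-methyl-2-butene, t-BuOH/THF/H2O, rt
Reagents that add atoms: sodium chlorite, [Na+].[O-]Cl=O
Why: The Pinnick oxidation converts hindered aryl aldehydes to acids under buffered conditions, and the alkene scavenger keeps hypochlorous acid away from the allyl ether and the electron-rich rings.

Step 14
Reactants: 18 diaryl ether acid
Product: 19 seco hydroxy acid: 4-(benzyloxy)-3-[(benzyloxy)carbonyl]-2-[4-(benzyloxy)-3-[(benzyloxy)methyl]-5-(tert-butoxycarbonyl)-2-hydroxyphenoxy]-6-methylbenzoic acid
Conditions: Pd(PPh3)4 (5 mol%), morpholine, THF, rt; dilute HCl work-up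
Reagents that add atoms: none
Why: In this Tsuji–Trost deallylation zerovalent palladium ionises the aryl allyl ether to a π-allyl complex that morpholine captures, leaving benzyl and tert-butyl groups untouched.

Step 15
Reactants: 19 seco hydroxy acid
Product: 20 depsidone B4 tert-butyl ester: 4-benzyl 7-tert-butyl 3,8-bis(benzyloxy)-9-[(benzyloxy)methyl]-1-methyl-11-oxo-11H-dibenzo[b,e][1,4]dioxepine-4,7-dicarboxylate
Conditions: DCC, DMAP (cat.), CH2Cl2 (0.01 M), 0 °C → rt
Reagents that add atoms: none
Why: Carbodiimide-mediated (Steglich) lactonisation is the classical closure of the seven-membered depsidone ring from a 2-(2-hydroxyphenoxy)benzoic acid, and here the only free acid (on ring A, next to the methyl-bearing carbon) and the only free phenol (B1) are held next to each other by the diaryl ether.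

Step 16
Reactants: 20 depsidone B4 tert-butyl ester
Product: 21 depsidone B4 carboxylic acid with B5–H: 3,8-bis(benzyloxy)-4-[(benzyloxy)carbonyl]-9-[(benzyloxy)methyl]-1-methyl-11-oxo-11H-dibenzo[b,e][1,4]dioxepine-7-carboxylic acid
Conditions: TFA/CH2Cl2 (1:4), 0 °C → rt, short reaction time
Reagents that add atoms: none
Why: Acidolysis of the tert-butyl ester with loss of isobutene frees the B4 acid, while benzyl ethers, the benzyl ester and the depsidone aryl ester are stable to brief treatment with trifluoroacetic acid.

Step 17
Reactants: 21 depsidone B4 carboxylic acid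
Product: 23 tetrabenzyl-protected depsidone phthalide, via B5-bromomethyl acid 22 (not isolated)
Conditions: Pd(OAc)2 (10 mol%), K2HPO4 (3 equiv), CH2Br2 (solvent), 140 °C, sealed tube
Reagents that add atoms: dibromomethane, BrCBr
Why: The potassium carboxylate at B4 binds divalent palladium and delivers it to B5, where the C–H bond is cleaved by concerted metalation–deprotonation to a five-membered palladacycle, and oxidative addition of CH2Br2 to a tetravalent palladium species followed by C–C reductive elimination places a bromomethyl group on B5. The carboxylate then displaces the benzylic bromide in an intramolecular SN2 reaction, a 5-exo-tet closure that forms the γ-lactone. The closest known reaction type is the palladium-catalysed, carboxylate-directed ortho C–H alkylation of benzoic acids with dihaloalkanes followed by lactonisation, which gives phthalides from CH2Br2. No stereocentre is formed. Site selectivity is the only selectivity needed and is secured by the substrate: B4–CO2H is the single free acid, its other ortho position B3 carries a benzyloxy group, and the ring A carboxyl is a benzyl ester with no ortho hydrogen. The phosphate buffer should trap the two equivalents of HBr so that the benzyl groups and the depsidone ester survive.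

Step 18
Reactants: 23 tetrabenzyl-protected depsidone phthalide
Product: 24 conneotricone
Conditions: H2 (1 atm), 10% Pd/C, EtOAc/THF, rt, stopped after uptake of four equivalents
Reagents that add atoms: none
Why: Catalytic hydrogenolysis should cleave the two aryl benzyl ethers, the benzyl ester and the O–CH2Ph bond of the B2 benzyloxymethyl group, while the benzylic C–O bonds on the hexasubstituted ring B (B2–CH2OH and the phthalide CH2–O) should be much slower to cleave in neutral solvent because that crowded ring adsorbs poorly on the catalyst.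

**Compound list**

1 | 2,6-difluoro-4-methylbenzoic acid | Cc1cc(F)c(C(=O)O)c(F)c1 | starting material
2 | benzyl 2,6-difluoro-4-methylbenzoate | Cc1cc(F)c(C(=O)OCc2ccccc2)c(F)c1 | intermediate
3 | benzyl 2-(benzyloxy)-6-fluoro-4-methylbenzoate | Cc1cc(F)c(C(=O)OCc2ccccc2)c(OCc2ccccc2)c1 | intermediate
4 | benzyl 6-(benzyloxy)-3-bromo-2-fluoro-4-methylbenzoate | Cc1cc(OCc2ccccc2)c(C(=O)OCc2ccccc2)c(F)c1Br | intermediate
5 | ring A arylmagnesium chloride: [4-(benzyloxy)-3-[(benzyloxy)carbonyl]-2-fluoro-6-methylphenyl]magnesium chloride | Cc1cc(OCc2ccccc2)c(C(=O)OCc2ccccc2)c(F)c1[Mg]Cl | intermediate (not isolated)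
6 | benzyl 6-(benzyloxy)-2-fluoro-3-formyl-4-methylbenzoate | Cc1cc(OCc2ccccc2)c(C(=O)OCc2ccccc2)c(F)c1C=O | intermediate
7 | 2,4-dihydroxybenzoic acid | O=C(O)c1ccc(O)cc1O | starting material
8 | tert-butyl 2,4-dihydroxybenzoate | CC(C)(C)OC(=O)c1ccc(O)cc1O | intermediate
9 | tert-butyl 4-(allyloxy)-2-hydroxybenzoate | C=CCOc1ccc(C(=O)OC(C)(C)C)c(O)c1 | intermediate
10 | tert-butyl 4-(allyloxy)-3-formyl-2-hydroxybenzoate | C=CCOc1ccc(C(=O)OC(C)(C)C)c(O)c1C=O | intermediate
11 | tert-butyl 4-(allyloxy)-2-hydroxy-3-(hydroxymethyl)benzoate | C=CCOc1ccc(C(=O)OC(C)(C)C)c(O)c1CO | intermediate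
12 | tert-butyl 4-(allyloxy)-2-(benzyloxy)-3-[(benzyloxy)methyl]benzoate | C=CCOc1ccc(C(=O)OC(C)(C)C)c(OCc2ccccc2)c1COCc1ccccc1 | intermediate
13 | tert-butyl 4-(allyloxy)-2-(benzyloxy)-3-[(benzyloxy)methyl]-5-iodobenzoate | C=CCOc1c(I)cc(C(=O)OC(C)(C)C)c(OCc2ccccc2)c1COCc1ccccc1 | intermediate
14 | ring B arylmagnesium chloride (MgCl in place of I in 13) | C=CCOc1c([Mg]Cl)cc(C(=O)OC(C)(C)C)c(OCc2ccccc2)c1COCc1ccccc1 | intermediate (not isolated)
15 | dimethyl arylboronate (B(OMe)2 in place of I in 13) | C=CCOc1c(B(OC)OC)cc(C(=O)OC(C)(C)C)c(OCc2ccccc2)c1COCc1ccccc1 | intermediate (not isolated)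
16 | tert-butyl 4-(allyloxy)-2-(benzyloxy)-3-[(benzyloxy)methyl]-5-hydroxybenzoate | C=CCOc1c(O)cc(C(=O)OC(C)(C)C)c(OCc2ccccc2)c1COCc1ccccc1 | intermediate
17 | diaryl ether aldehyde: benzyl 2-[2-(allyloxy)-4-(benzyloxy)-3-[(benzyloxy)methyl]-5-(tert-butoxycarbonyl)phenoxy]-6-(benzyloxy)-3-formyl-4-methylbenzoate | Cc1cc(OCc2ccccc2)c(C(=O)OCc2ccccc2)c(Oc2cc(C(=O)OC(C)(C)C)c(OCc3ccccc3)c(COCc3ccccc3)c2OCC=C)c1C=O | intermediate
18 | diaryl ether acid (CO2H in place of CHO in 17) | Cc1cc(OCc2ccccc2)c(C(=O)OCc2ccccc2)c(Oc2cc(C(=O)OC(C)(C)C)c(OCc3ccccc3)c(COCc3ccccc3)c2OCC=C)c1C(=O)O | intermediate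
19 | seco hydroxy acid (free B1–OH and free ring A carboxylic acid next to the methyl-bearing carbon) | Cc1cc(OCc2ccccc2)c(C(=O)OCc2ccccc2)c(Oc2cc(C(=O)OC(C)(C)C)c(OCc3ccccc3)c(COCc3ccccc3)c2O)c1C(=O)O | intermediate
20 | depsidone B4 tert-butyl ester: 4-benzyl 7-tert-butyl 3,8-bis(benzyloxy)-9-[(benzyloxy)methyl]-1-methyl-11-oxo-11H-dibenzo[b,e][1,4]dioxepine-4,7-dicarboxylate | Cc1cc(OCc3ccccc3)c(C(=O)OCc3ccccc3)c2c1C(=O)Oc1c(COCc3ccccc3)c(OCc3ccccc3)c(C(=O)OC(C)(C)C)cc1O2 | intermediate
21 | depsidone B4 carboxylic acid with B5–H: 3,8-bis(benzyloxy)-4-[(benzyloxy)carbonyl]-9-[(benzyloxy)methyl]-1-methyl-11-oxo-11H-dibenzo[b,e][1,4]dioxepine-7-carboxylic acid | Cc1cc(OCc3ccccc3)c(C(=O)OCc3ccccc3)c2c1C(=O)Oc1c(COCc3ccccc3)c(OCc3ccccc3)c(C(=O)O)cc1O2 | intermediate (key-step substrate)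
22 | B5-bromomethyl acid (CH2Br on B5 of 21) | Cc1cc(OCc3ccccc3)c(C(=O)OCc3ccccc3)c2c1C(=O)Oc1c(COCc3ccccc3)c(OCc3ccccc3)c(C(=O)O)c(CBr)c1O2 | intermediate (not isolated)
23 | tetrabenzyl-protected depsidone phthalide (ring A benzyl ether and benzyl ester, B3–OBn, B2–CH2OBn; γ-lactone B4–C(=O)–O–CH2–B5) | Cc1cc(OCc4ccccc4)c(C(=O)OCc4ccccc4)c2c1C(=O)Oc1c(COCc4ccccc4)c(OCc4ccccc4)c3c(c1O2)COC3=O | intermediate (key-step product)
24 | conneotricone | Cc1cc(O)c(C(=O)O)c2c1C(=O)Oc1c(CO)c(O)c3c(c1O2)COC3=O | target

**Summary**

Total step count: 18.
Longest linear sequence: 14 steps (steps 5–18, from 2,4-dihydroxybenzoic acid). The ring A arm (steps 1–4) joins at step 12.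

Steps most likely to fail:

1. Step 17. The carboxylate may be O-alkylated by CH2Br2 faster than B5 is palladated, palladation at the crowded B5 position may be slow, and HBr that is not buffered quickly enough could strip benzyl groups at 140 °C. The fallback sets out from 21 and replaces the one-pot annulation by a stepwise construction of the same two bonds. Palladium-catalysed, carboxylate-directed ortho C–H iodination (Pd(OAc)2 cat., PhI(OAc)2, I2, DMF, 60 °C) should give the B5-iodo depsidone acid F1, ring A being deactivated toward uncatalysed iodination by its two carbonyl groups. Stille coupling with (tributylstannyl)methanol (Pd(PPh3)4, dioxane, 90 °C) should then give the B5-(hydroxymethyl) depsidone acid F2. This lactonises with catalytic TsOH in CH2Cl2 and the route is rejoined at 23.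

2. Step 18. Reduction may run on past the benzyl ether stage at B2 (hydrogenolytic loss of the benzylic hydroxyl), or the two hindered aryl benzyl ethers may be cleaved incompletely. The fallback sets out from 23 and uses non-reductive Lewis-acid debenzylation at low temperature: BCl3 with pentamethylbenzene as cation scavenger, CH2Cl2, −78 → −20 °C, then aqueous work-up. This reaches 24 directly and no new compound arises (F0).

3. Step 3. Bromination may go partly ortho to the benzyloxy group or, by a radical path, into the benzylic methyl group, and the isomers would be carried forward. The fallback sets out from 3 and replaces electrophilic halogenation by directed deprotonation. TMPMgCl·LiCl (THF, 0 °C → rt) should magnesiate the ring C–H flanked by F and CH3, the most acidic ring position, and give the same arylmagnesium species 5. Quenching with DMF as in step 4 rejoins the route at 6, and no new compound arises (F0).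

Further compounds
F1 | step 17 | B5-iodo depsidone acid (iodine on B5 of 21) | Cc1cc(OCc3ccccc3)c(C(=O)OCc3ccccc3)c2c1C(=O)Oc1c(COCc3ccccc3)c(OCc3ccccc3)c(C(=O)O)c(I)c1O2
F2 | step 17 | B5-(hydroxymethyl) depsidone acid (CH2OH on B5 of 21) | Cc1cc(OCc3ccccc3)c(C(=O)OCc3ccccc3)c2c1C(=O)Oc1c(COCc3ccccc3)c(OCc3ccccc3)c(C(=O)O)c(CO)c1O2
F0 | step 18 | none | none
F0 | step 3 | none | none
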